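**Retrosynthetic overview**

- The C40 chain is cut at C11=C12 and C11'=C12' (two Wittig reactions on the C10 trienedial): ε-C15 phosphonium salt + dial gives a C25 phosphonium salt, which is joined last to a β-C15 keto-enal that already carries the C19 dodecenoate.
- β half: the C8–C9 bond comes from a Nozaki–Hiyama–Kishi coupling of an actinol-derived cyclohexenylacetaldehyde with a C4 vinyl iodide whose C19 and C11 oxygens are told apart by ynoate hydrostannation; the β ring is bought with (4R,6R)-actinol.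
- ε half: the feature used is the array O–C3'–C4'H=C5'(CH3)–C6'H of the ε ring, a masked 3-methyl-enone in which C4' is an unsubstituted CH between the oxygenated carbon and the methyl-bearing carbon. Taking C4' out leaves 2,4,4-trimethylcyclopent-2-enone, with C6' as its β-carbon.
- The ε ring is therefore made by dienyl conjugate addition to that cyclopentenone (sets C6'), silyl trapping, and insertion of a CBr unit as C4' by dibromocarbene cyclopropanation and electrocyclic ring enlargement; a Corey–Bakshi–Shibata reduction then sets C3'.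
- Order of ring formation: β ring purchased; cyclopentene purchased, then cyclopropane, then the six-membered ε ring, all in the key step.

Key step: step 2

Remark: positions are given in carotenoid numbering (C1–C20 for the β half, primed numbers for the ε half); all polyene steps are run under argon in subdued light.
Remark: L* is the phosphoramidite from 1,1'-bi-2-naphthol and C2-symmetric bis(1-phenylethyl)amine (diol and amine of unlike configuration); its sense of induction on enone 3 is to be found in one calibration run, which settles the choice of enantiomer.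

**Step 1**
Reactants: 1 (E)-3-methylpent-2-en-4-yn-1-ol
Product: 2 (E)-tert-butyldimethyl[(3-methylpent-2-en-4-yn-1-yl)oxy]silane
Conditions: TBSCl, imidazole, DMF, 0 → 25 °C
Reagents that add atoms: tert-butyldimethylsilyl chloride, CC(C)(C)[Si](C)(C)Cl
Why: Standard imidazole-mediated silylation of a primary allylic alcohol, which masks the hydroxyl against iBu2AlH and the organocopper chemistry of step 2.

**Step 2**
Reactants: 2 (E)-tert-butyldimethyl[(3-methylpent-2-en-4-yn-1-yl)oxy]silane; 3 2,4,4-trimethylcyclopent-2-en-1-one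
Product: 8 (R)-2-bromo-4-[(1E,3E)-5-(tert-butyldimethylsilyloxy)-3-methylpenta-1,3-dien-1-yl]-3,5,5-trimethylcyclohex-2-en-1-one, via dienylalane 4 (not isolated), via aluminium enolate 5 (not isolated), via silyl enol ether 6 (not isolated), via dibromocyclopropane 7 (not isolated)
Conditions: iBu2AlH, hexane, 50 °C; then 3, CuTC (C5H3CuO2S, 10 mol %), L* (11 mol %, enantiomer giving the (R)-enolate 5), Et2O, −30 °C; TMSOTf, −30 → 0 °C; pentane, filtration through basic Al2O3 under argon; CHBr3 (1.25 equiv), KOtBu (1.2 equiv), pentane, −30 °C; cold filtration; 2,6-lutidine, toluene, 25 → 40 °C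
Reagents that add atoms: bromoform, BrC(Br)Br
Why: syn-Hydroalumination of the terminal alkyne gives the (E,E)-dienylalane 4, whose dienyl group is transferred 1,4 to enone 3 by the chiral copper–phosphoramidite catalyst; O-silylation of the aluminium enolate 5 fixes the enol double bond between the former carbonyl carbon and the methyl-bearing carbon (6), dibromocarbene adds to this most electron-rich, tetrasubstituted double bond (7), and ionisation of the endo bromide with disrotatory two-electron electrocyclic opening of the ring-fusion bond, followed by loss of Me3SiBr, inserts the CBr carbon as C4' and should give the six-membered 2-bromoenone 8. The closest known reaction types are the copper-catalysed asymmetric conjugate addition of alkenylalanes to trisubstituted cyclic enones with silyl trapping of the aluminium enolate, and the dihalocarbene one-carbon ring expansion of cyclic silyl enol ethers to 2-halocycloalk-2-enones. The cyclopropane is closed by a cheletropic [2+1] addition, and the six-membered ring is not closed by a cyclisation at all but results from electrocyclic cleavage of the zero-atom bridge of the bicyclo[3.1.0]hexane, so that the five-membered ring grows by one carbon. The only stereocentre that is kept, C6', is set by the ligand on copper (face selection on the planar enone); the two cyclopropane centres are of no consequence, because one bromine is always endo and both carbons end up sp2. The step needs (a) insertion between C3' and C5' only, secured by the regiodefined enolate that the conjugate addition leaves behind, (b) attack of the carbene on the silyl enol ether and not on the diene, secured by its tetrasubstituted oxygen-donor character and by about one equivalent of carbene, and (c) no γ-deprotonation at C6' of 8, secured by a slight deficit of base, cold filtration before the ring opening and 2,6-lutidine as the only base present on warming.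

**Step 3**
Reactants: 8 (R)-2-bromo-4-[(1E,3E)-5-(tert-butyldimethylsilyloxy)-3-methylpenta-1,3-dien-1-yl]-3,5,5-trimethylcyclohex-2-en-1-one
Product: 9 (1R,4R)-2-bromo-4-[(1E,3E)-5-(tert-butyldimethylsilyloxy)-3-methylpenta-1,3-dien-1-yl]-3,5,5-trimethylcyclohex-2-en-1-ol
Conditions: (S)-Me-CBS oxazaborolidine (0.3 equiv), catecholborane, toluene, −78 °C
Reagents that add atoms: none
Why: Corey–Bakshi–Shibata reduction in which the 2-bromoalkenyl arm is the large group, so that the (S)-catalyst should deliver hydride to the face giving the (1R)-carbinol (trans to the side chain) under reagent control, the remote C4 centre exerting little bias and any (4S) material from step 2 becoming a separable diastereomer.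

**Step 4**
Reactants: 9 (1R,4R)-2-bromo-4-[(1E,3E)-5-(tert-butyldimethylsilyloxy)-3-methylpenta-1,3-dien-1-yl]-3,5,5-trimethylcyclohex-2-en-1-ol
Product: 11 (1R,4R)-4-[(1E,3E)-5-(tert-butyldimethylsilyloxy)-3-methylpenta-1,3-dien-1-yl]-3,5,5-trimethylcyclohex-2-en-1-ol, via dilithio intermediate 10 (not isolated)
Conditions: t-BuLi (3.3 equiv), Et2O, −78 °C; then MeOH, −78 → 0 °C
Reagents that add atoms: none
Why: Lithium–bromine exchange on the lithium alkoxide followed by protonation of the alkenyllithium replaces Br by H without touching a stereocentre, the exchange being much faster at −78 °C than addition to the diene or deprotonation at C6'.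

**Step 5**
Reactants: 11 (1R,4R)-4-[(1E,3E)-5-(tert-butyldimethylsilyloxy)-3-methylpenta-1,3-dien-1-yl]-3,5,5-trimethylcyclohex-2-en-1-ol
Product: 12 tert-butyl{[(1R,4R)-4-[(1E,3E)-5-(tert-butyldimethylsilyloxy)-3-methylpenta-1,3-dien-1-yl]-3,5,5-trimethylcyclohex-2-en-1-yl]oxy}dimethylsilane
Conditions: TBSCl, imidazole, DMF, 25 °C
Reagents that add atoms: tert-butyldimethylsilyl chloride, CC(C)(C)[Si](C)(C)Cl
Why: Standard silylation that shields the ionisable allylic C3' hydroxyl during the phosphonium, Wittig and acid steps that follow.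

**Step 6**
Reactants: 12 tert-butyl{[(1R,4R)-4-[(1E,3E)-5-(tert-butyldimethylsilyloxy)-3-methylpenta-1,3-dien-1-yl]-3,5,5-trimethylcyclohex-2-en-1-yl]oxy}dimethylsilane
Product: 13 (2E,4E)-5-[(1R,4R)-4-(tert-butyldimethylsilyloxy)-2,6,6-trimethylcyclohex-2-en-1-yl]-3-methylpenta-2,4-dien-1-ol
Conditions: HF·pyridine, pyridine, THF, 0 °C
Reagents that add atoms: none
Why: Buffered fluoride desilylation is sterically selective for the primary silyl ether over the secondary ring silyl ether.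

**Step 7**
Reactants: 13 (2E,4E)-5-[(1R,4R)-4-(tert-butyldimethylsilyloxy)-2,6,6-trimethylcyclohex-2-en-1-yl]-3-methylpenta-2,4-dien-1-ol
Product: 15 {(2E,4E)-5-[(1R,4R)-4-(tert-butyldimethylsilyloxy)-2,6,6-trimethylcyclohex-2-en-1-yl]-3-methylpenta-2,4-dien-1-yl}triphenylphosphonium bromide, via allylic bromide 14 (not isolated)
Conditions: CBr4, PPh3, CH2Cl2, −20 °C; then PPh3, 25 °C
Reagents that add atoms: carbon tetrabromide, BrC(Br)(Br)Br; triphenylphosphine, c1ccc(cc1)P(c1ccccc1)c1ccccc1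
Why: Appel bromination under neutral conditions (no allyl cation, so the diene geometry is kept) followed by SN2 quaternisation of PPh3 at the primary allylic carbon.

**Step 8**
Reactants: 15 {(2E,4E)-5-[(1R,4R)-4-(tert-butyldimethylsilyloxy)-2,6,6-trimethylcyclohex-2-en-1-yl]-3-methylpenta-2,4-dien-1-yl}triphenylphosphonium bromide; 16 (2E,4E,6E)-2,7-dimethylocta-2,4,6-trienedial
Product: 18 (2E,4E,6E,8E,10E,12E)-13-[(1R,4R)-4-(tert-butyldimethylsilyloxy)-2,6,6-trimethylcyclohex-2-en-1-yl]-2,7,11-trimethyltrideca-2,4,6,8,10,12-hexaenal, via ylide 17 (not isolated)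
Conditions: NaN(SiMe3)2, THF, −78 °C; then added to 16 (2.5 equiv), −78 → 0 °C; then I2 (cat.), CH2Cl2, diffuse light
Reagents that add atoms: none
Why: Wittig olefination in which the excess of dialdehyde should hold the reaction at mono-condensation, the new C11'=C12' bond being equilibrated to the E form (the Z form is the sterically hindered one) by iodine-catalysed isomerisation.

**Step 9**
Reactants: 18 (2E,4E,6E,8E,10E,12E)-13-[(1R,4R)-4-(tert-butyldimethylsilyloxy)-2,6,6-trimethylcyclohex-2-en-1-yl]-2,7,11-trimethyltrideca-2,4,6,8,10,12-hexaenal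
Product: 19 (2E,4E,6E,8E,10E,12E)-13-[(1R,4R)-4-(tert-butyldimethylsilyloxy)-2,6,6-trimethylcyclohex-2-en-1-yl]-2,7,11-trimethyltrideca-2,4,6,8,10,12-hexaen-1-ol
Conditions: NaBH4, MeOH/CH2Cl2, 0 °C
Reagents that add atoms: none
Why: Borohydride reduces the polyenal in the 1,2 sense, as in the retinal-to-retinol reduction.

**Step 10**
Reactants: 19 (2E,4E,6E,8E,10E,12E)-13-[(1R,4R)-4-(tert-butyldimethylsilyloxy)-2,6,6-trimethylcyclohex-2-en-1-yl]-2,7,11-trimethyltrideca-2,4,6,8,10,12-hexaen-1-ol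
Product: 20 {(2E,4E,6E,8E,10E,12E)-13-[(1R,4R)-4-(tert-butyldimethylsilyloxy)-2,6,6-trimethylcyclohex-2-en-1-yl]-2,7,11-trimethyltrideca-2,4,6,8,10,12-hexaen-1-yl}triphenylphosphonium bromide
Conditions: PPh3·HBr, CH2Cl2, 0 °C
Reagents that add atoms: triphenylphosphine hydrobromide, Br.c1ccc(cc1)P(c1ccccc1)c1ccccc1
Why: SN1-type phosphonium salt formation, in which the hexaenyl carbinol is ionised to a fully delocalised cation that PPh3 captures at its primary terminus (the reaction that turns retinol into its Wittig salt), while the far less basic silyl ether at C3' should not ionise at 0 °C.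

**Step 11**
Reactants: 21 tert-butyldimethyl(prop-2-yn-1-yloxy)silane
Product: 23 ethyl 4-(tert-butyldimethylsilyloxy)but-2-ynoate, via lithium acetylide 22 (not isolated)
Conditions: n-BuLi, THF, −78 °C; then ClCO2Et, −78 → 0 °C
Reagents that add atoms: ethyl chloroformate, CCOC(=O)Cl
Why: C-Acylation of a lithium acetylide with a chloroformate, which makes the future C19 an ester carbon and keeps the future C11 as a silyl ether.

**Step 12**
Reactants: 23 ethyl 4-(tert-butyldimethylsilyloxy)but-2-ynoate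
Product: 24 ethyl (E)-4-(tert-butyldimethylsilyloxy)-2-(tributylstannyl)but-2-enoate
Conditions: Bu3SnH, Pd(PPh3)4 (2 mol %), THF, 0 → 25 °C
Reagents that add atoms: tributyltin hydride, CCCC[SnH](CCCC)CCCC
Why: Palladium-catalysed syn-hydrostannation of an ynoate places tin α to the ester and hydrogen cis to it, which fixes the geometry in which the two CH2O carbons (future C19 and C11) are cis and the future C8–C9 bond is trans to C11.

**Step 13**
Reactants: 24 ethyl (E)-4-(tert-butyldimethylsilyloxy)-2-(tributylstannyl)but-2-enoate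
Product: 25 ethyl (E)-4-(tert-butyldimethylsilyloxy)-2-iodobut-2-enoate
Conditions: I2, CH2Cl2, 0 °C
Reagents that add atoms: iodine, I-I
Why: Iododestannylation proceeds with retention of the double-bond geometry.

**Step 14**
Reactants: 25 ethyl (E)-4-(tert-butyldimethylsilyloxy)-2-iodobut-2-enoate
Product: 26 (E)-4-(tert-butyldimethylsilyloxy)-2-iodobut-2-en-1-ol
Conditions: iBu2AlH (2.5 equiv), CH2Cl2, −78 °C
Reagents that add atoms: none
Why: 1,2-Reduction of the enoate to the allylic alcohol leaves the alkenyl iodide intact and frees only the C19 oxygen.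

**Step 15**
Reactants: 27 (4R,6R)-4-hydroxy-2,2,6-trimethylcyclohexan-1-one
Product: 28 (4R,6R)-4-(tert-butyldimethylsilyloxy)-2,2,6-trimethylcyclohexan-1-one
Conditions: TBSCl, imidazole, DMF, 25 °C
Reagents that add atoms: tert-butyldimethylsilyl chloride, CC(C)(C)[Si](C)(C)Cl
Why: Standard silylation of the secondary alcohol that becomes the C3 hydroxyl of the β ring.

**Step 16**
Reactants: 28 (4R,6R)-4-(tert-butyldimethylsilyloxy)-2,2,6-trimethylcyclohexan-1-one
Product: 30 (R)-4-(tert-butyldimethylsilyloxy)-2,6,6-trimethylcyclohex-1-en-1-yl trifluoromethanesulfonate, via potassium enolate 29 (not isolated)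
Conditions: KN(SiMe3)2, THF, −78 °C; then PhNTf2, −78 → 0 °C
Reagents that add atoms: N-phenylbis(trifluoromethanesulfonimide), O=S(=O)(N(c1ccccc1)S(=O)(=O)C(F)(F)F)C(F)(F)F
Why: Enolisation is possible only toward the methyl-bearing carbon (the other α-carbon is quaternary), so O-triflation gives one regiodefined enol triflate and erases the C6 centre of actinol as planned.

**Step 17**
Reactants: 30 (R)-4-(tert-butyldimethylsilyloxy)-2,6,6-trimethylcyclohex-1-en-1-yl trifluoromethanesulfonate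
Product: 31 (R)-tert-butyldimethyl[(3,5,5-trimethyl-4-vinylcyclohex-3-en-1-yl)oxy]silane
Conditions: CH2=CHSnBu3, Pd2(dba)3 (2.5 mol %), AsPh3, LiCl, NMP, 60 °C
Reagents that add atoms: tributyl(vinyl)stannane, C=C[Sn](CCCC)(CCCC)CCCC
Why: Stille coupling of the hindered cyclohexenyl triflate, with the weakly bound arsine ligand and chloride speeding up transmetalation, brings in C7 and C8.

**Step 18**
Reactants: 31 (R)-tert-butyldimethyl[(3,5,5-trimethyl-4-vinylcyclohex-3-en-1-yl)oxy]silane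
Product: 33 2-[(R)-4-(tert-butyldimethylsilyloxy)-2,6,6-trimethylcyclohex-1-en-1-yl]ethan-1-ol, via alkylborane 32 (not isolated)
Conditions: 9-BBN, THF, 0 → 25 °C; then NaOH, H2O2, 0 °C
Reagents that add atoms: hydrogen peroxide, OO
Why: Hydroboration–oxidation with the bulky borane adds boron only to the terminal CH2 of the vinyl group and leaves the tetrasubstituted ring alkene untouched.

**Step 19**
Reactants: 33 2-[(R)-4-(tert-butyldimethylsilyloxy)-2,6,6-trimethylcyclohex-1-en-1-yl]ethan-1-ol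
Product: 34 2-[(R)-4-(tert-butyldimethylsilyloxy)-2,6,6-trimethylcyclohex-1-en-1-yl]acetaldehyde
Conditions: Dess–Martin periodinane, NaHCO3, CH2Cl2, 0 °C
Reagents that add atoms: none
Why: Buffered Dess–Martin oxidation gives the β,γ-unsaturated aldehyde without acid or base that could move the ring double bond into conjugation.

**Step 20**
Reactants: 34 2-[(R)-4-(tert-butyldimethylsilyloxy)-2,6,6-trimethylcyclohex-1-en-1-yl]acetaldehyde; 26 (E)-4-(tert-butyldimethylsilyloxy)-2-iodobut-2-en-1-ol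
Product: 35 (E)-5-(tert-butyldimethylsilyloxy)-3-(hydroxymethyl)-1-[(R)-4-(tert-butyldimethylsilyloxy)-2,6,6-trimethylcyclohex-1-en-1-yl]pent-3-en-2-ol (both C8 epimers)
Conditions: CrCl2 (4 equiv), NiCl2 (2 mol %), DMF/THF, 25 °C
Reagents that add atoms: none
Why: Nozaki–Hiyama–Kishi coupling, in which the alkenylchromium formed with retention adds only to the aldehyde and tolerates the free hydroxyl and the enolisable aldehyde; the C8 carbinol forms without control, which does not matter because step 22 oxidises it.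

**Step 21**
Reactants: 35 (E)-5-(tert-butyldimethylsilyloxy)-3-(hydroxymethyl)-1-[(R)-4-(tert-butyldimethylsilyloxy)-2,6,6-trimethylcyclohex-1-en-1-yl]pent-3-en-2-ol; 36 (E)-dodec-2-enoic acid
Product: 37 [(E)-4-(tert-butyldimethylsilyloxy)-2-{1-hydroxy-2-[(R)-4-(tert-butyldimethylsilyloxy)-2,6,6-trimethylcyclohex-1-en-1-yl]ethyl}but-2-en-1-yl] (E)-dodec-2-enoate (both C8 epimers)
Conditions: EDC·HCl, DMAP (0.1 equiv), CH2Cl2, −20 °C
Reagents that add atoms: none
Why: Steglich esterification should acylate the primary allylic C19 hydroxyl well before the hindered secondary C8 hydroxyl, and it avoids the acid chloride that could deconjugate the enoate through a ketene.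

**Step 22**
Reactants: 37 [(E)-4-(tert-butyldimethylsilyloxy)-2-{1-hydroxy-2-[(R)-4-(tert-butyldimethylsilyloxy)-2,6,6-trimethylcyclohex-1-en-1-yl]ethyl}but-2-en-1-yl] (E)-dodec-2-enoate
Product: 38 [(E)-4-(tert-butyldimethylsilyloxy)-2-{2-[(R)-4-(tert-butyldimethylsilyloxy)-2,6,6-trimethylcyclohex-1-en-1-yl]acetyl}but-2-en-1-yl] (E)-dodec-2-enoate
Conditions: Dess–Martin periodinane, NaHCO3, CH2Cl2, 0 °C
Reagents that add atoms: none
Why: Dess–Martin oxidation of the only free (allylic, secondary) hydroxyl installs the C8 ketone and merges the two epimers.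

**Step 23**
Reactants: 38 [(E)-4-(tert-butyldimethylsilyloxy)-2-{2-[(R)-4-(tert-butyldimethylsilyloxy)-2,6,6-trimethylcyclohex-1-en-1-yl]acetyl}but-2-en-1-yl] (E)-dodec-2-enoate
Product: 39 [(E)-4-hydroxy-2-{2-[(R)-4-hydroxy-2,6,6-trimethylcyclohex-1-en-1-yl]acetyl}but-2-en-1-yl] (E)-dodec-2-enoate
Conditions: HF·pyridine, THF, 0 → 25 °C
Reagents that add atoms: none
Why: Fluoride desilylation under mildly acidic conditions removes both silyl ethers and spares the allylic ester and the β,γ-unsaturated ketone, which a basic fluoride source would endanger.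

**Step 24**
Reactants: 39 [(E)-4-hydroxy-2-{2-[(R)-4-hydroxy-2,6,6-trimethylcyclohex-1-en-1-yl]acetyl}but-2-en-1-yl] (E)-dodec-2-enoate
Product: 40 [(E)-2-{2-[(R)-4-hydroxy-2,6,6-trimethylcyclohex-1-en-1-yl]acetyl}-4-oxobut-2-en-1-yl] (E)-dodec-2-enoate
Conditions: MnO2, CH2Cl2, 25 °C
Reagents that add atoms: none
Why: Manganese dioxide oxidises only the allylic primary alcohol (C11), the homoallylic secondary C3 hydroxyl being inert to it.

**Step 25**
Reactants: 20 {(2E,4E,6E,8E,10E,12E)-13-[(1R,4R)-4-(tert-butyldimethylsilyloxy)-2,6,6-trimethylcyclohex-2-en-1-yl]-2,7,11-trimethyltrideca-2,4,6,8,10,12-hexaen-1-yl}triphenylphosphonium bromide; 40 [(E)-2-{2-[(R)-4-hydroxy-2,6,6-trimethylcyclohex-1-en-1-yl]acetyl}-4-oxobut-2-en-1-yl] (E)-dodec-2-enoate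
Product: 42 (3R,3'R,6'R)-3'-(tert-butyldimethylsilyloxy)-3-hydroxy-8-oxo-7,8-dihydro-β,ε-caroten-19-yl (E)-dodec-2-enoate, via ylide 41 (not isolated)
Conditions: NaN(SiMe3)2 (0.95 equiv on 20), THF, −78 °C; then 40, −78 → −20 °C; then I2 (cat.), benzene, diffuse light, 25 °C
Reagents that add atoms: none
Why: Wittig olefination in which the preformed ylide should add at low temperature to the aldehyde, the most electrophilic site of 40, faster than to the ketone or in the conjugate sense, the free C3 hydroxyl being too weakly acidic to quench it; the new C11=C12 bond is equilibrated to the E form by iodine catalysis.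

**Step 26**
Reactants: 42 (3R,3'R,6'R)-3'-(tert-butyldimethylsilyloxy)-3-hydroxy-8-oxo-7,8-dihydro-β,ε-caroten-19-yl (E)-dodec-2-enoate
Product: 43 (3R,3'R,6'R)-3,3'-dihydroxy-8-oxo-7,8-dihydro-β,ε-caroten-19-yl (E)-dodec-2-enoate
Conditions: HF·pyridine, pyridine, THF, 0 °C
Reagents that add atoms: none
Why: Buffered fluoride desilylation frees the allylic C3' hydroxyl without ionising it and leaves the ester, the ketone and the polyene unchanged.

**Compound list**

1 | (E)-3-methylpent-2-en-4-yn-1-ol | C#C/C(C)=C/CO | starting material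
2 | (E)-tert-butyldimethyl[(3-methylpent-2-en-4-yn-1-yl)oxy]silane | C#C/C(C)=C/CO[Si](C)(C)C(C)(C)C | intermediate
3 | 2,4,4-trimethylcyclopent-2-en-1-one | CC1=CC(C)(C)CC1=O | starting material
4 | [(1E,3E)-5-(tert-butyldimethylsilyloxy)-3-methylpenta-1,3-dien-1-yl]diisobutylalane | CC(C)C[Al](CC(C)C)/C=C/C(C)=C/CO[Si](C)(C)C(C)(C)C | intermediate
5 | diisobutylaluminium (R)-3-[(1E,3E)-5-(tert-butyldimethylsilyloxy)-3-methylpenta-1,3-dien-1-yl]-2,4,4-trimethylcyclopent-1-en-1-olate | CC(C)(C)[Si](C)(C)OC/C=C(C)/C=C/[C@H]1C(C)=C(O[Al](CC(C)C)CC(C)C)CC1(C)C | intermediate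
6 | {[(R)-3-[(1E,3E)-5-(tert-butyldimethylsilyloxy)-3-methylpenta-1,3-dien-1-yl]-2,4,4-trimethylcyclopent-1-en-1-yl]oxy}trimethylsilane | CC(C)(C)[Si](C)(C)OC/C=C(C)/C=C/[C@H]1C(C)=C(O[Si](C)(C)C)CC1(C)C | intermediate
7 | (4R)-6,6-dibromo-4-[(1E,3E)-5-(tert-butyldimethylsilyloxy)-3-methylpenta-1,3-dien-1-yl]-3,3,5-trimethyl-1-(trimethylsilyloxy)bicyclo[3.1.0]hexane (cyclopropane carbons as formed, anti adduct expected) | CC(C)(C)[Si](C)(C)OC/C=C(C)/C=C/[C@H]1C2(C)C(Br)(Br)C2(O[Si](C)(C)C)CC1(C)C | intermediate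
8 | (R)-2-bromo-4-[(1E,3E)-5-(tert-butyldimethylsilyloxy)-3-methylpenta-1,3-dien-1-yl]-3,5,5-trimethylcyclohex-2-en-1-one | CC(C)(C)[Si](C)(C)OC/C=C(C)/C=C/[C@H]1C(C)=C(Br)C(=O)CC1(C)C | intermediate
9 | (1R,4R)-2-bromo-4-[(1E,3E)-5-(tert-butyldimethylsilyloxy)-3-methylpenta-1,3-dien-1-yl]-3,5,5-trimethylcyclohex-2-en-1-ol | CC(C)(C)[Si](C)(C)OC/C=C(C)/C=C/[C@H]1C(C)=C(Br)[C@H](O)CC1(C)C | intermediate
10 | lithium (1R,4R)-4-[(1E,3E)-5-(tert-butyldimethylsilyloxy)-3-methylpenta-1,3-dien-1-yl]-2-lithio-3,5,5-trimethylcyclohex-2-en-1-olate | CC(C)(C)[Si](C)(C)OC/C=C(C)/C=C/[C@H]1C(C)=C([Li])[C@H](O[Li])CC1(C)C | intermediate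
11 | (1R,4R)-4-[(1E,3E)-5-(tert-butyldimethylsilyloxy)-3-methylpenta-1,3-dien-1-yl]-3,5,5-trimethylcyclohex-2-en-1-ol | CC(C)(C)[Si](C)(C)OC/C=C(C)/C=C/[C@H]1C(C)=C[C@H](O)CC1(C)C | intermediate
12 | tert-butyl{[(1R,4R)-4-[(1E,3E)-5-(tert-butyldimethylsilyloxy)-3-methylpenta-1,3-dien-1-yl]-3,5,5-trimethylcyclohex-2-en-1-yl]oxy}dimethylsilane | CC(C)(C)[Si](C)(C)OC/C=C(C)/C=C/[C@H]1C(C)=C[C@H](O[Si](C)(C)C(C)(C)C)CC1(C)C | intermediate
13 | (2E,4E)-5-[(1R,4R)-4-(tert-butyldimethylsilyloxy)-2,6,6-trimethylcyclohex-2-en-1-yl]-3-methylpenta-2,4-dien-1-ol | OC/C=C(C)/C=C/[C@H]1C(C)=C[C@H](O[Si](C)(C)C(C)(C)C)CC1(C)C | intermediate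
14 | {[(1R,4R)-4-[(1E,3E)-5-bromo-3-methylpenta-1,3-dien-1-yl]-3,5,5-trimethylcyclohex-2-en-1-yl]oxy}(tert-butyl)dimethylsilane | BrC/C=C(C)/C=C/[C@H]1C(C)=C[C@H](O[Si](C)(C)C(C)(C)C)CC1(C)C | intermediate
15 | {(2E,4E)-5-[(1R,4R)-4-(tert-butyldimethylsilyloxy)-2,6,6-trimethylcyclohex-2-en-1-yl]-3-methylpenta-2,4-dien-1-yl}triphenylphosphonium bromide | [Br-].c1ccc(cc1)[P+](c1ccccc1)(c1ccccc1)C/C=C(C)/C=C/[C@H]1C(C)=C[C@H](O[Si](C)(C)C(C)(C)C)CC1(C)C | intermediate
16 | (2E,4E,6E)-2,7-dimethylocta-2,4,6-trienedial | O=C/C(C)=C/C=C/C=C(C)/C=O | starting material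
17 | ylide of 15 (phosphonium C11' carbanion) | c1ccc(cc1)[P+](c1ccccc1)(c1ccccc1)[CH-]/C=C(C)/C=C/[C@H]1C(C)=C[C@H](O[Si](C)(C)C(C)(C)C)CC1(C)C | intermediate
18 | (2E,4E,6E,8E,10E,12E)-13-[(1R,4R)-4-(tert-butyldimethylsilyloxy)-2,6,6-trimethylcyclohex-2-en-1-yl]-2,7,11-trimethyltrideca-2,4,6,8,10,12-hexaenal | O=C/C(C)=C/C=C/C=C(C)/C=C/C=C(C)/C=C/[C@H]1C(C)=C[C@H](O[Si](C)(C)C(C)(C)C)CC1(C)C | intermediate
19 | (2E,4E,6E,8E,10E,12E)-13-[(1R,4R)-4-(tert-butyldimethylsilyloxy)-2,6,6-trimethylcyclohex-2-en-1-yl]-2,7,11-trimethyltrideca-2,4,6,8,10,12-hexaen-1-ol | OC/C(C)=C/C=C/C=C(C)/C=C/C=C(C)/C=C/[C@H]1C(C)=C[C@H](O[Si](C)(C)C(C)(C)C)CC1(C)C | intermediate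
20 | {(2E,4E,6E,8E,10E,12E)-13-[(1R,4R)-4-(tert-butyldimethylsilyloxy)-2,6,6-trimethylcyclohex-2-en-1-yl]-2,7,11-trimethyltrideca-2,4,6,8,10,12-hexaen-1-yl}triphenylphosphonium bromide | [Br-].c1ccc(cc1)[P+](c1ccccc1)(c1ccccc1)C/C(C)=C/C=C/C=C(C)/C=C/C=C(C)/C=C/[C@H]1C(C)=C[C@H](O[Si](C)(C)C(C)(C)C)CC1(C)C | intermediate
21 | tert-butyldimethyl(prop-2-yn-1-yloxy)silane | C#CCO[Si](C)(C)C(C)(C)C | starting material
22 | lithium acetylide of 21 | [Li]C#CCO[Si](C)(C)C(C)(C)C | intermediate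
23 | ethyl 4-(tert-butyldimethylsilyloxy)but-2-ynoate | CCOC(=O)C#CCO[Si](C)(C)C(C)(C)C | intermediate
24 | ethyl (E)-4-(tert-butyldimethylsilyloxy)-2-(tributylstannyl)but-2-enoate | CCOC(=O)/C(=C\CO[Si](C)(C)C(C)(C)C)[Sn](CCCC)(CCCC)CCCC | intermediate
25 | ethyl (E)-4-(tert-butyldimethylsilyloxy)-2-iodobut-2-enoate | CCOC(=O)/C(I)=C\CO[Si](C)(C)C(C)(C)C | intermediate
26 | (E)-4-(tert-butyldimethylsilyloxy)-2-iodobut-2-en-1-ol | OC/C(I)=C\CO[Si](C)(C)C(C)(C)C | intermediate
27 | (4R,6R)-4-hydroxy-2,2,6-trimethylcyclohexan-1-one (actinol) | O=C1C(C)(C)C[C@H](O)C[C@H]1C | starting material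
28 | (4R,6R)-4-(tert-butyldimethylsilyloxy)-2,2,6-trimethylcyclohexan-1-one | O=C1C(C)(C)C[C@H](O[Si](C)(C)C(C)(C)C)C[C@H]1C | intermediate
29 | potassium (R)-4-(tert-butyldimethylsilyloxy)-2,6,6-trimethylcyclohex-1-en-1-olate | [K]OC1=C(C)C[C@@H](O[Si](C)(C)C(C)(C)C)CC1(C)C | intermediate
30 | (R)-4-(tert-butyldimethylsilyloxy)-2,6,6-trimethylcyclohex-1-en-1-yl trifluoromethanesulfonate | FC(F)(F)S(=O)(=O)OC1=C(C)C[C@@H](O[Si](C)(C)C(C)(C)C)CC1(C)C | intermediate
31 | (R)-tert-butyldimethyl[(3,5,5-trimethyl-4-vinylcyclohex-3-en-1-yl)oxy]silane | C=CC1=C(C)C[C@@H](O[Si](C)(C)C(C)(C)C)CC1(C)C | intermediate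
32 | 9-{2-[(R)-4-(tert-butyldimethylsilyloxy)-2,6,6-trimethylcyclohex-1-en-1-yl]ethyl}-9-borabicyclo[3.3.1]nonane | C1CC2CCCC(C1)B2CCC1=C(C)C[C@@H](O[Si](C)(C)C(C)(C)C)CC1(C)C | intermediate
33 | 2-[(R)-4-(tert-butyldimethylsilyloxy)-2,6,6-trimethylcyclohex-1-en-1-yl]ethan-1-ol | OCCC1=C(C)C[C@@H](O[Si](C)(C)C(C)(C)C)CC1(C)C | intermediate
34 | 2-[(R)-4-(tert-butyldimethylsilyloxy)-2,6,6-trimethylcyclohex-1-en-1-yl]acetaldehyde | O=CCC1=C(C)C[C@@H](O[Si](C)(C)C(C)(C)C)CC1(C)C | intermediate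
35 | (E)-5-(tert-butyldimethylsilyloxy)-3-(hydroxymethyl)-1-[(R)-4-(tert-butyldimethylsilyloxy)-2,6,6-trimethylcyclohex-1-en-1-yl]pent-3-en-2-ol (C8 epimers) | OC/C(=C\CO[Si](C)(C)C(C)(C)C)C(O)CC1=C(C)C[C@@H](O[Si](C)(C)C(C)(C)C)CC1(C)C | intermediate
36 | (E)-dodec-2-enoic acid | CCCCCCCCC/C=C/C(=O)O | starting material
37 | [(E)-4-(tert-butyldimethylsilyloxy)-2-{1-hydroxy-2-[(R)-4-(tert-butyldimethylsilyloxy)-2,6,6-trimethylcyclohex-1-en-1-yl]ethyl}but-2-en-1-yl] (E)-dodec-2-enoate (C8 epimers) | CCCCCCCCC/C=C/C(=O)OC/C(=C\CO[Si](C)(C)C(C)(C)C)C(O)CC1=C(C)C[C@@H](O[Si](C)(C)C(C)(C)C)CC1(C)C | intermediate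
38 | [(E)-4-(tert-butyldimethylsilyloxy)-2-{2-[(R)-4-(tert-butyldimethylsilyloxy)-2,6,6-trimethylcyclohex-1-en-1-yl]acetyl}but-2-en-1-yl] (E)-dodec-2-enoate | CCCCCCCCC/C=C/C(=O)OC/C(=C\CO[Si](C)(C)C(C)(C)C)C(=O)CC1=C(C)C[C@@H](O[Si](C)(C)C(C)(C)C)CC1(C)C | intermediate
39 | [(E)-4-hydroxy-2-{2-[(R)-4-hydroxy-2,6,6-trimethylcyclohex-1-en-1-yl]acetyl}but-2-en-1-yl] (E)-dodec-2-enoate | CCCCCCCCC/C=C/C(=O)OC/C(=C\CO)C(=O)CC1=C(C)C[C@@H](O)CC1(C)C | intermediate
40 | [(E)-2-{2-[(R)-4-hydroxy-2,6,6-trimethylcyclohex-1-en-1-yl]acetyl}-4-oxobut-2-en-1-yl] (E)-dodec-2-enoate | CCCCCCCCC/C=C/C(=O)OC/C(=C\C=O)C(=O)CC1=C(C)C[C@@H](O)CC1(C)C | intermediate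
41 | ylide of 20 (phosphonium C12 carbanion) | c1ccc(cc1)[P+](c1ccccc1)(c1ccccc1)[CH-]/C(C)=C/C=C/C=C(C)/C=C/C=C(C)/C=C/[C@H]1C(C)=C[C@H](O[Si](C)(C)C(C)(C)C)CC1(C)C | intermediate
42 | (3R,3'R,6'R)-3'-(tert-butyldimethylsilyloxy)-3-hydroxy-8-oxo-7,8-dihydro-β,ε-caroten-19-yl (E)-dodec-2-enoate | CCCCCCCCC/C=C/C(=O)OC\C(=C/C=C/C(C)=C/C=C/C=C(C)/C=C/C=C(C)/C=C/[C@H]1C(C)=C[C@H](O[Si](C)(C)C(C)(C)C)CC1(C)C)C(=O)CC1=C(C)C[C@@H](O)CC1(C)C | intermediate
43 | (3R,3'R,6'R)-3,3'-dihydroxy-8-oxo-7,8-dihydro-β,ε-caroten-19-yl (E)-dodec-2-enoate | CCCCCCCCC/C=C/C(=O)OC\C(=C/C=C/C(C)=C/C=C/C=C(C)/C=C/C=C(C)/C=C/[C@H]1C(C)=C[C@H](O)CC1(C)C)C(=O)CC1=C(C)C[C@@H](O)CC1(C)C | target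

**Step count and risks**

Total step count: 26. Longest linear sequence: 12 steps (steps 1–10, 25 and 26; the β-half line, steps 15–26, is equally long).

Steps most likely to fail:

Step 2. The copper-catalysed transfer of the dienyl group to an enone that is hindered on both sides (α-methyl, neighbouring quaternary carbon) may be slow or poorly face-selective. The carbene may also attack the side-chain diene, and base may erase the C6' configuration by γ-deprotonation once the bromoenone has formed. The fallback gives up catalyst control and resolves instead, in separate, isolated stages; it sets out from alane 4 and enone 3. Ligand-free CuBr·SMe2 catalysis of the conjugate addition should give the racemic aluminium enolate F1, and TMSOTf the racemic silyl enol ether F2, which is isolated by short-path distillation. CHBr3/KOtBu then leads through the racemic dibromocyclopropane F3 to the racemic bromoenone F4. The reduction of step 3, which is reagent-controlled, should turn both enantiomers into (1R)-carbinols, that is into 9 and its (1R,4S)-diastereomer F5, which are separated by chromatography. The route is rejoined at compound 9.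

Step 25. The ylide may add in the conjugate sense at C10 of the acyloxymethyl enone with loss of the C19 carboxylate, C7 may be enolised, and the E selectivity may be low. The fallback keeps C8 at the alcohol level through the Wittig reaction and sets out from compound 37. HF·pyridine/pyridine at 0 °C removes only the primary silyl ether to give the primary alcohol F6, and TEMPO/PhI(OAc)2 oxidises only this primary allylic hydroxyl to the hydroxy-enal F7, in which C10 is no longer β to a ketone. Wittig reaction with two equivalents of ylide 41 should give the C8 carbinol F8, MnO2 oxidises the polyenylic C8 hydroxyl to the bis-silyl ketone F9, and HF·pyridine removes both silyl groups. The route is rejoined at compound 43.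

Step 10. The acid may ionise or desilylate the allylic C3' ether, and the polyenyl cation may give double-bond migration or E/Z scrambling. The fallback avoids the cation and sets out from compound 19. Ac2O/pyridine gives the allylic acetate F10; Pd(PPh3)4 (cat.) and PPh3 in THF at 25 °C should convert it through a π-allylpalladium intermediate (Tsuji–Trost-type substitution by the phosphine) into the phosphonium acetate F11, and NaN(SiMe3)2 deprotonates this salt. The route is rejoined at compound 41.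

**Further compounds**

F1 | step 2 | racemic diisobutylaluminium 3-[(1E,3E)-5-(tert-butyldimethylsilyloxy)-3-methylpenta-1,3-dien-1-yl]-2,4,4-trimethylcyclopent-1-en-1-olate | CC(C)(C)[Si](C)(C)OC/C=C(C)/C=C/C1C(C)=C(O[Al](CC(C)C)CC(C)C)CC1(C)C
F2 | step 2 | racemic {[3-[(1E,3E)-5-(tert-butyldimethylsilyloxy)-3-methylpenta-1,3-dien-1-yl]-2,4,4-trimethylcyclopent-1-en-1-yl]oxy}trimethylsilane | CC(C)(C)[Si](C)(C)OC/C=C(C)/C=C/C1C(C)=C(O[Si](C)(C)C)CC1(C)C
F3 | step 2 | racemic 6,6-dibromo-4-[(1E,3E)-5-(tert-butyldimethylsilyloxy)-3-methylpenta-1,3-dien-1-yl]-3,3,5-trimethyl-1-(trimethylsilyloxy)bicyclo[3.1.0]hexane | CC(C)(C)[Si](C)(C)OC/C=C(C)/C=C/C1C2(C)C(Br)(Br)C2(O[Si](C)(C)C)CC1(C)C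
F4 | step 2 | racemic 2-bromo-4-[(1E,3E)-5-(tert-butyldimethylsilyloxy)-3-methylpenta-1,3-dien-1-yl]-3,5,5-trimethylcyclohex-2-en-1-one | CC(C)(C)[Si](C)(C)OC/C=C(C)/C=C/C1C(C)=C(Br)C(=O)CC1(C)C
F5 | step 2 | (1R,4S)-2-bromo-4-[(1E,3E)-5-(tert-butyldimethylsilyloxy)-3-methylpenta-1,3-dien-1-yl]-3,5,5-trimethylcyclohex-2-en-1-ol | CC(C)(C)[Si](C)(C)OC/C=C(C)/C=C/[C@@H]1C(C)=C(Br)[C@H](O)CC1(C)C
F6 | step 25 | [(E)-4-hydroxy-2-{1-hydroxy-2-[(R)-4-(tert-butyldimethylsilyloxy)-2,6,6-trimethylcyclohex-1-en-1-yl]ethyl}but-2-en-1-yl] (E)-dodec-2-enoate (C8 epimers) | CCCCCCCCC/C=C/C(=O)OC/C(=C\CO)C(O)CC1=C(C)C[C@@H](O[Si](C)(C)C(C)(C)C)CC1(C)C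
F7 | step 25 | [(E)-2-{1-hydroxy-2-[(R)-4-(tert-butyldimethylsilyloxy)-2,6,6-trimethylcyclohex-1-en-1-yl]ethyl}-4-oxobut-2-en-1-yl] (E)-dodec-2-enoate (C8 epimers) | CCCCCCCCC/C=C/C(=O)OC/C(=C\C=O)C(O)CC1=C(C)C[C@@H](O[Si](C)(C)C(C)(C)C)CC1(C)C
F8 | step 25 | (3R,3'R,6'R)-3,3'-bis(tert-butyldimethylsilyloxy)-8-hydroxy-7,8-dihydro-β,ε-caroten-19-yl (E)-dodec-2-enoate (C8 epimers) | CCCCCCCCC/C=C/C(=O)OC\C(=C/C=C/C(C)=C/C=C/C=C(C)/C=C/C=C(C)/C=C/[C@H]1C(C)=C[C@H](O[Si](C)(C)C(C)(C)C)CC1(C)C)C(O)CC1=C(C)C[C@@H](O[Si](C)(C)C(C)(C)C)CC1(C)C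
F9 | step 25 | (3R,3'R,6'R)-3,3'-bis(tert-butyldimethylsilyloxy)-8-oxo-7,8-dihydro-β,ε-caroten-19-yl (E)-dodec-2-enoate | CCCCCCCCC/C=C/C(=O)OC\C(=C/C=C/C(C)=C/C=C/C=C(C)/C=C/C=C(C)/C=C/[C@H]1C(C)=C[C@H](O[Si](C)(C)C(C)(C)C)CC1(C)C)C(=O)CC1=C(C)C[C@@H](O[Si](C)(C)C(C)(C)C)CC1(C)C
F10 | step 10 | (2E,4E,6E,8E,10E,12E)-13-[(1R,4R)-4-(tert-butyldimethylsilyloxy)-2,6,6-trimethylcyclohex-2-en-1-yl]-2,7,11-trimethyltrideca-2,4,6,8,10,12-hexaen-1-yl acetate | CC(=O)OC/C(C)=C/C=C/C=C(C)/C=C/C=C(C)/C=C/[C@H]1C(C)=C[C@H](O[Si](C)(C)C(C)(C)C)CC1(C)C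
F11 | step 10 | {(2E,4E,6E,8E,10E,12E)-13-[(1R,4R)-4-(tert-butyldimethylsilyloxy)-2,6,6-trimethylcyclohex-2-en-1-yl]-2,7,11-trimethyltrideca-2,4,6,8,10,12-hexaen-1-yl}triphenylphosphonium acetate | CC(=O)[O-].c1ccc(cc1)[P+](c1ccccc1)(c1ccccc1)C/C(C)=C/C=C/C=C(C)/C=C/C=C(C)/C=C/[C@H]1C(C)=C[C@H](O[Si](C)(C)C(C)(C)C)CC1(C)C
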